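The runs come from a simulation for an exercise; the scatter is artificial.

In this closed flask, under the steps proposed, [spent carrier] + [fresh carrier] + [spent catalyst], the last being the off-cycle form, stays at the 5.0 mM charged. The meeting took that balance as its frame and the dawn run, which is this flask followed so far, as its evidence.

| flask | substrate | salt in the second phase | spent carrier | remark | time | volume of the second phase over the first |
|---|---|---|---|---|---|---|
| dawn | 0.10 M | 0.095 M | 5 mM | the very flask that is asked about, followed so far |  |  |
| flask | 0.10 M | 0.0950 M | 5.0 mM |  | 1.5 h | 0.25 |

- dawn (time / min: product / %, crystals / %): 10.0: 13.8, 0; 20.0: 23.5, 0; 25.0: 27.5, 0; 40.0: 35.1, 0.9; 50.0: 40.4, 0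

(readings scatter by 0.5 percentage points)

- what is said of product includes crystals
- in the second phase: salt in the second phase, spent salt in the second phase; everything else is in the first
- charges count per volume of the first phase; a concentration in a rate is the amount of a species over the volume of its own phase; every rate counts per litre of the first phase
- crystals is a solid; its amount is given per volume of the solution
- the numbers in the tables scatter with a standard deviation of 0.5 percentage points
- steps that have been proposed: spent carrier + salt in the second phase <-> fresh carrier + spent salt in the second phase; substrate + fresh carrier -> product + spent carrier; spent carrier -> spent catalyst; crystals <-> product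
- the earlier runs hold the two phases in the same ratio of volumes as the flask asked about

1. product and crystals together at 1.5 h, in percent of the substrate charged
2. concentration of product in solution at 1.5 h, in percent of saturation

Minutes. I reported that product formed at 0.00913 min⁻¹ of the charge between 10.0 min and 25.0 min, but at a lower 0.00516 min⁻¹ between 25.0 min and 50.0 min. Those two rates put the fade time at 35.0 min, the time over which the rate of product formation falls by a factor of e. I argued that the rate at the last reading times the fade time leaves a tail of 12.6% of the charge still to come. Adding the part of that tail due by 1.5 h gave me 49.0% for y.

On crystals I held that one reading of 0.9%, against a scatter of 0.5 percentage points and followed by 0%, is probably noise, that saturation may then lie above about 40.4% of the charge, and that the readings give no figure for sat.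

The author of the forecast, who saw the same runs, entered 52% and 100%, saying “Pure exponential decay of the catalyst gives about 52%”, which is higher than my figure.

This flask gave 49.6%, with crystals at 0% and [product] at 82.6% of saturation, so the forecast's sat stood 17 points too high.

    spent carrier + salt in the second phase ⇌ fresh carrier + spent salt in the second phase (K = 0.980, k = 15.0 M⁻¹ min⁻¹)
    substrate + fresh carrier → product + spent carrier (k = 3.60 M⁻¹ min⁻¹)
    spent carrier → spent catalyst (k = 0.0280 min⁻¹)
    crystals ⇌ product, rate k4*(cs4 - [product]) while solid is left; crystals form when [product] > cs4 (solubility = 0.0600 M, k = 0.220 min⁻¹)

The result of this flask lies 0.60 points above the 49.0% from the fade time. At 0.309 h in this flask, fresh carrier falls back 5.5 times faster than it goes on, and the forward reversible step uses spent carrier 150 times faster than spent catalyst forms. At 1.50 h the catalyst charged stands as 19.5% spent carrier, 16.1% fresh carrier and 64.4% spent catalyst. For this flask left until 2.5 h, the fade time gives 52.3% of product and crystals together, and that flask holds 54.6%.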